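The tetrahydrofuran ring A (O–C7(aryl)–C8–C8'(OH)–C9') is made by ring contraction. An asymmetric hetero-Diels–Alder reaction sets C7 in a 2-aryl-2,3-dihydro-4H-pyran-4-one, whose 3-diazo derivative undergoes a photochemical Wolff rearrangement. In one operation the six-membered ring becomes the five-membered ring A and the former carbonyl carbon is expelled as the C9 ester branch on C8. The step exploits the C7(O,aryl)–C8(C9) 1,2-relationship and leaves C8'=C9' as an enol ether for later oxidation. Ring B (O–C7'–C8'–C8–C9) and the tertiary C8'–OH then arise together by Norrish–Yang photocyclization of the derived tetrahydrofuran-3-one benzyl ether.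

Key step: step 6

Remarks
- Locants: C7, C8, C9 belong to the unit whose C8 carries hydrogen; C7', C8', C9' to the unit whose C8' carries the hydroxyl. Ar = 3,5-dimethoxy-4-(triisopropylsilyloxy)phenyl. The target is (7S,8R,7'R,8'S), i.e. (1S,2R,5R,6S) in bicyclo[3.3.0]octane numbering.
- Assumption: the (S)-BINOL–titanium catalyst of step 4 is taken to deliver the (S)-pyranone; if the sense of induction proves opposite, (R)-BINOL is used.

Step 1
Reactants: 1 syringaldehyde
Product: 2 3,5-dimethoxy-4-(triisopropylsilyloxy)benzaldehyde (ArCHO)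
Conditions: iPr3SiCl, imidazole, DMF, 23 °C
Reagents that add atoms: triisopropylsilyl chloride, CC(C)[Si](Cl)(C(C)C)C(C)C
Why: Imidazole-promoted O-silylation of the phenol; the hindered aryl silyl ether should survive the bases, hydrides, borane and irradiation used later and is removed by fluoride at the end.

Step 2
Reactants: 2 ArCHO
Product: 3 [3,5-dimethoxy-4-(triisopropylsilyloxy)phenyl]methanol (ArCH2OH)
Conditions: NaBH4, MeOH/THF, 0 °C
Reagents that add atoms: none
Why: Borohydride reduction of the aldehyde to the benzylic alcohol leaves the aryl silyl ether untouched.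

Step 3
Reactants: 3 ArCH2OH
Product: 4 5-(bromomethyl)-1,3-dimethoxy-2-(triisopropylsilyloxy)benzene (ArCH2Br)
Conditions: CBr4, PPh3, CH2Cl2, 0 °C
Reagents that add atoms: tetrabromomethane, BrC(Br)(Br)Br
Why: Appel bromination under neutral conditions converts the electron-rich benzylic alcohol into the bromide without acid that could ionise it; the bromide is used at once.

Step 4
Reactants: 2 ArCHO; 5 Danishefsky's diene, (E)-1-methoxy-3-(trimethylsilyloxy)buta-1,3-diene
Product: 7 (S)-2-Ar-2,3-dihydro-4H-pyran-4-one, via aldol adduct 6 (not isolated)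
Conditions: (S)-BINOL (20 mol %), Ti(OiPr)4 (10 mol %), 4 Å MS, Et2O, −20 °C; then CF3CO2H, CH2Cl2, 0 °C
Reagents that add atoms: none
Why: Catalytic asymmetric hetero-Diels–Alder reaction in its Mukaiyama-aldol/cyclization mode: the chiral BINOL–titanium Lewis acid selects the aldehyde face and so sets C7, and acid closes the pyranone by conjugate addition–elimination of methanol.

Step 5
Reactants: 7 (S)-2-Ar-2,3-dihydro-4H-pyran-4-one
Product: 9 (R)-3-diazo-2-Ar-2,3-dihydro-4H-pyran-4-one (same spatial arrangement at the aryl carbon as in 7), via trifluoroacetyl ketone 8 (not isolated)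
Conditions: LiN(SiMe3)2, THF, −78 °C; CF3CO2CH2CF3; then MsN3, Et3N, H2O, MeCN, 23 °C
Reagents that add atoms: methanesulfonyl azide, CS(=O)(=O)N=[N+]=[N-]
Why: Detrifluoroacetylative diazo transfer: C3 is the only enolisable position of the vinylogous ester, its kinetic lithium enolate is trifluoroacetylated, and the activated 1,3-dicarbonyl accepts the diazo group from the sulfonyl azide with loss of the trifluoroacetyl group, C7 being untouched.

Step 6
Reactants: 9 (R)-3-diazo-2-Ar-2,3-dihydro-4H-pyran-4-one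
Product: 12 methyl (2S,3S)-2-Ar-2,3-dihydrofuran-3-carboxylate (trans), via ketene 10 (not isolated), via cis ester 11 (not isolated)
Conditions: hν (350 nm, Pyrex), MeOH, 0 °C; then DBU (0.2 equiv), 23 °C
Reagents that add atoms: methanol, CO
Why: Irradiation of the s-cis-locked α-diazoketone expels N2 with concerted 1,2-shift of the vinylic ring carbon (pyranone C5, the future C8') from the carbonyl carbon to the diazo carbon, giving ring-contracted ketene 10 whose exocyclic carbon is the former ring carbonyl (future C9); methanol adds to give the ester. The closest known reaction type is the photochemical Wolff ring contraction of cyclic α-diazoketones, for example 3-diazochroman-4-ones to 2,3-dihydrobenzofuran-3-carboxylates. No ring is closed by a cyclization: ring A arises from the six-membered ring by the 1,2-shift alone, so no Baldwin-type closure is involved. C7 is a spectator and keeps its configuration; the new C8 stereocenter is first set by protonation of the ester enol anti to the C7 aryl group (cis, 11) and is then brought to trans by DBU equilibration under thermodynamic control by that aryl group. The step needs the Wolff shift to win over 1,2-hydride shift from C7 (which would give the 4-pyranone) and over O–H insertion into methanol, which the fixed s-cis geometry and direct irradiation at low temperature should secure; in the equilibration, loss of the endocyclic β-oxygen is a disfavoured retro-5-endo-trig process and α-reprotonation of the dienolate should be faster than γ-reprotonation.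

Step 7
Reactants: 12 methyl (2S,3S)-2-Ar-2,3-dihydrofuran-3-carboxylate
Product: 13 [(2S,3R)-2-Ar-2,3-dihydrofuran-3-yl]methanol
Conditions: iBu2AlH, CH2Cl2, −78 °C; aqueous Rochelle salt work-up
Reagents that add atoms: none
Why: Hydride reduction of the ester to the primary alcohol at low temperature with a neutral work-up spares the acid-sensitive enol ether and touches no stereocenter.

Step 8
Reactants: 13 [(2S,3R)-2-Ar-2,3-dihydrofuran-3-yl]methanol; 4 ArCH2Br
Product: 14 (2S,3R)-2-Ar-3-[(ArCH2O)methyl]-2,3-dihydrofuran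
Conditions: NaH, THF, 0 °C; then 4, Bu4NI (cat.), 0 → 23 °C
Reagents that add atoms: none
Why: Williamson ether synthesis between the primary alkoxide and the reactive benzylic bromide installs the C9–O–C7' tether that will become ring B.

Step 9
Reactants: 14 (2S,3R)-2-Ar-3-[(ArCH2O)methyl]-2,3-dihydrofuran
Product: 16 (3S,4S,5S)-5-Ar-4-[(ArCH2O)methyl]tetrahydrofuran-3-ol, via alkylborane 15 (not isolated)
Conditions: BH3·THF, THF, 0 → 23 °C; then H2O2, pH 7 phosphate buffer, 0 → 23 °C
Reagents that add atoms: hydrogen peroxide, OO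
Why: Hydroboration–oxidation of the cyclic enol ether places boron on the β-carbon C8' for electronic reasons and anti to the neighbouring C8 substituent; the carbinol configuration is of no consequence since it is oxidised next.

Step 10
Reactants: 16 (3S,4S,5S)-5-Ar-4-[(ArCH2O)methyl]tetrahydrofuran-3-ol
Product: 17 (4R,5S)-5-Ar-4-[(ArCH2O)methyl]dihydrofuran-3(2H)-one
Conditions: Dess–Martin periodinane, CH2Cl2, 0 → 23 °C
Reagents that add atoms: none
Why: Dess–Martin oxidation of the secondary alcohol under near-neutral conditions gives the β-alkoxy ketone without β-elimination, and the 4,5-trans arrangement carried in is also the thermodynamic one.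

Step 11
Reactants: 17 (4R,5S)-5-Ar-4-[(ArCH2O)methyl]dihydrofuran-3(2H)-one
Product: 19 (1S,2R,5R,6S)-2,6-bis-Ar-3,7-dioxabicyclo[3.3.0]octan-1-ol, via biradical 18 (not isolated)
Conditions: hν (medium-pressure Hg lamp, Pyrex filter), degassed benzene, 23 °C
Reagents that add atoms: none
Why: Norrish–Yang photocyclization: the excited ketone abstracts the δ-hydrogen of the benzylic ether carbon C7' through a six-membered transition state and the 1,5-biradical closes ring B, the tether from C8 enforcing cis fusion (C8'–OH cis to H8) and the C7' aryl group expected to take the exo position.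

Step 12
Reactants: 19 (1S,2R,5R,6S)-2,6-bis-Ar-3,7-dioxabicyclo[3.3.0]octan-1-ol
Product: 20 8-hydroxysyringaresinol
Conditions: Bu4NF, AcOH, THF, 0 °C
Reagents that add atoms: none
Why: Fluoride-mediated cleavage of both aryl silyl ethers, buffered with acetic acid so that the liberated phenoxides do not open the benzylic ethers through quinone methides.

Compound list
1 | syringaldehyde (4-hydroxy-3,5-dimethoxybenzaldehyde) | COc1cc(C=O)cc(OC)c1O | starting material
2 | 3,5-dimethoxy-4-(triisopropylsilyloxy)benzaldehyde | COc1cc(C=O)cc(OC)c1O[Si](C(C)C)(C(C)C)C(C)C | intermediate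
3 | [3,5-dimethoxy-4-(triisopropylsilyloxy)phenyl]methanol | COc1cc(CO)cc(OC)c1O[Si](C(C)C)(C(C)C)C(C)C | intermediate
4 | 5-(bromomethyl)-1,3-dimethoxy-2-(triisopropylsilyloxy)benzene | COc1cc(CBr)cc(OC)c1O[Si](C(C)C)(C(C)C)C(C)C | intermediate
5 | Danishefsky's diene, (E)-1-methoxy-3-(trimethylsilyloxy)buta-1,3-diene | CO/C=C/C(=C)O[Si](C)(C)C | starting material
6 | (S,E)-5-Ar-1-methoxy-5-(trimethylsilyloxy)pent-1-en-3-one (Mukaiyama aldol adduct, not isolated) | CO/C=C/C(=O)C[C@H](O[Si](C)(C)C)c1cc(OC)c(O[Si](C(C)C)(C(C)C)C(C)C)c(OC)c1 | intermediate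
7 | (S)-2-Ar-2,3-dihydro-4H-pyran-4-one | O=C1C=CO[C@H](c2cc(OC)c(O[Si](C(C)C)(C(C)C)C(C)C)c(OC)c2)C1 | intermediate
8 | (2S)-2-Ar-3-(trifluoroacetyl)-2,3-dihydro-4H-pyran-4-one (C3 epimers and enol, not isolated) | O=C1C=CO[C@H](c2cc(OC)c(O[Si](C(C)C)(C(C)C)C(C)C)c(OC)c2)C1C(=O)C(F)(F)F | intermediate
9 | (R)-3-diazo-2-Ar-2,3-dihydro-4H-pyran-4-one | O=C1C=CO[C@H](c2cc(OC)c(O[Si](C(C)C)(C(C)C)C(C)C)c(OC)c2)C1=[N+]=[N-] | intermediate
10 | (R)-2-Ar-3-(oxomethylidene)-2,3-dihydrofuran (ketene, not isolated) | O=C=C1C=CO[C@@H]1c2cc(OC)c(O[Si](C(C)C)(C(C)C)C(C)C)c(OC)c2 | intermediate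
11 | methyl (2S,3R)-2-Ar-2,3-dihydrofuran-3-carboxylate (cis, not isolated) | COC(=O)[C@@H]1C=CO[C@@H]1c2cc(OC)c(O[Si](C(C)C)(C(C)C)C(C)C)c(OC)c2 | intermediate
12 | methyl (2S,3S)-2-Ar-2,3-dihydrofuran-3-carboxylate (trans) | COC(=O)[C@H]1C=CO[C@@H]1c2cc(OC)c(O[Si](C(C)C)(C(C)C)C(C)C)c(OC)c2 | intermediate
13 | [(2S,3R)-2-Ar-2,3-dihydrofuran-3-yl]methanol (trans) | OC[C@H]1C=CO[C@@H]1c2cc(OC)c(O[Si](C(C)C)(C(C)C)C(C)C)c(OC)c2 | intermediate
14 | (2S,3R)-2-Ar-3-[(ArCH2O)methyl]-2,3-dihydrofuran | COc1cc(COC[C@H]2C=CO[C@@H]2c3cc(OC)c(O[Si](C(C)C)(C(C)C)C(C)C)c(OC)c3)cc(OC)c1O[Si](C(C)C)(C(C)C)C(C)C | intermediate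
15 | alkylborane from 14, drawn as the monoalkylborane: BH2 on ring C3 (C8'), trans to the C4 substituent, cis to the C5 aryl group (not isolated) | B[C@@H]1CO[C@H](c2cc(OC)c(O[Si](C(C)C)(C(C)C)C(C)C)c(OC)c2)[C@H]1COCc3cc(OC)c(O[Si](C(C)C)(C(C)C)C(C)C)c(OC)c3 | intermediate
16 | (3S,4S,5S)-5-Ar-4-[(ArCH2O)methyl]tetrahydrofuran-3-ol | O[C@@H]1CO[C@H](c2cc(OC)c(O[Si](C(C)C)(C(C)C)C(C)C)c(OC)c2)[C@H]1COCc3cc(OC)c(O[Si](C(C)C)(C(C)C)C(C)C)c(OC)c3 | intermediate
17 | (4R,5S)-5-Ar-4-[(ArCH2O)methyl]dihydrofuran-3(2H)-one | O=C1CO[C@H](c2cc(OC)c(O[Si](C(C)C)(C(C)C)C(C)C)c(OC)c2)[C@H]1COCc3cc(OC)c(O[Si](C(C)C)(C(C)C)C(C)C)c(OC)c3 | intermediate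
18 | 1,5-biradical from 17: carbinol radical at C8' and benzylic radical at C7' (not isolated) | O[C]1CO[C@H](c2cc(OC)c(O[Si](C(C)C)(C(C)C)C(C)C)c(OC)c2)[C@H]1CO[CH]c3cc(OC)c(O[Si](C(C)C)(C(C)C)C(C)C)c(OC)c3 | intermediate
19 | (1S,2R,5R,6S)-2,6-bis[3,5-dimethoxy-4-(triisopropylsilyloxy)phenyl]-3,7-dioxabicyclo[3.3.0]octan-1-ol | COc1cc([C@H]2OC[C@]3(O)[C@@H](c4cc(OC)c(O[Si](C(C)C)(C(C)C)C(C)C)c(OC)c4)OC[C@H]23)cc(OC)c1O[Si](C(C)C)(C(C)C)C(C)C | intermediate
20 | 8-hydroxysyringaresinol, (1S,2R,5R,6S)-2,6-bis(4-hydroxy-3,5-dimethoxyphenyl)-3,7-dioxabicyclo[3.3.0]octan-1-ol | COc1cc([C@H]2OC[C@]3(O)[C@@H](c4cc(OC)c(O)c(OC)c4)OC[C@H]23)cc(OC)c1O | target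

Total step count: 12. Longest linear sequence: 10 steps (steps 1 and 4 to 12); steps 2 and 3 form the side branch to bromide 4.

Steps most likely to fail

Step 6. The carbene-type pathways may overtake the Wolff shift (1,2-hydride shift from C7 leading to aromatisation as the 4-pyranone, or O–H insertion into methanol), and the base equilibration may move the enol-ether double bond into conjugation with the ester. The fallback is an auxiliary-controlled aldol route without diazo chemistry, setting out from aldehyde 2 and bromide 4 and returning at dihydrofuran ether 14. (S)-4-Benzyloxazolidin-2-one is N-acylated (n-BuLi, methyl 4-chloro-4-oxobutanoate) to (S)-4-benzyl-3-(4-methoxy-4-oxobutanoyl)oxazolidin-2-one F1. Its boron enolate (Bu2BOTf, iPr2NEt) undergoes the Evans syn-aldol reaction with 2, and the aldolate lactonises onto the methyl ester to give the trans lactone imide F2. NaBH4 in THF/H2O removes the auxiliary to give the hydroxymethyl lactone F3. Ag2O-mediated etherification with 4 gives the ether lactone F4, iBu2AlH at −78 °C gives the lactol F5, and dehydration with MsCl/Et3N gives 14.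

Step 11. δ-Hydrogen abstraction may be inefficient against α-cleavage of the excited ketone, and the biradical may close with poor facial selectivity at C7'. The fallback builds the C8'–C7' bond and the tertiary alcohol by ionic chemistry, setting out from ketone 17 and bromide 4 and returning at 19. Bromide 4 and PPh3 give the benzylic phosphonium bromide F6. Its ylide (KN(SiMe3)2, THF) undergoes a Wittig reaction with 17 to give the benzylidene tetrahydrofuran F7 as an alkene mixture. Dihydroxylation (OsO4 cat., N-methylmorpholine N-oxide) from the face anti to the C8 substituent gives the diol F8 with the C8'–OH correctly placed. Camphorsulfonic acid in CH2Cl2/MeOH then ionises the benzylic C7'–OH; the C9 ether oxygen attacks and loses its electron-rich benzyl group (debenzylative cycloetherification), closing ring B to 19 with the aryl group expected exo.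

Step 5. The lithium enolate may open the ring by retro-oxa-Michael loss of the β-oxygen, or trifluoroacetylation may be incomplete. The fallback avoids the enolate and the azide transfer, setting out from pyranone 7 and returning at diazoketone 9. Acid-mediated α-nitrosation through the enol (isoamyl nitrite, HCl, Et2O, 0 °C) gives the α-oximino ketone F9, which preformed chloramine with NaOH converts to 9 (Forster reaction).

Further compounds
F1 | step 6 | (S)-4-benzyl-3-(4-methoxy-4-oxobutanoyl)oxazolidin-2-one | COC(=O)CCC(=O)N1[C@@H](Cc2ccccc2)COC1=O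
F2 | step 6 | (S)-4-benzyl-3-[(2S,3S)-2-Ar-5-oxotetrahydrofuran-3-carbonyl]oxazolidin-2-one | O=C1C[C@H](C(=O)N2[C@@H](Cc3ccccc3)COC2=O)[C@@H](c4cc(OC)c(O[Si](C(C)C)(C(C)C)C(C)C)c(OC)c4)O1
F3 | step 6 | (4R,5S)-5-Ar-4-(hydroxymethyl)dihydrofuran-2(3H)-one | O=C1C[C@H](CO)[C@@H](c2cc(OC)c(O[Si](C(C)C)(C(C)C)C(C)C)c(OC)c2)O1
F4 | step 6 | (4R,5S)-5-Ar-4-[(ArCH2O)methyl]dihydrofuran-2(3H)-one | O=C1C[C@H](COCc2cc(OC)c(O[Si](C(C)C)(C(C)C)C(C)C)c(OC)c2)[C@@H](c3cc(OC)c(O[Si](C(C)C)(C(C)C)C(C)C)c(OC)c3)O1
F5 | step 6 | (4R,5S)-5-Ar-4-[(ArCH2O)methyl]tetrahydrofuran-2-ol (anomers) | OC1C[C@H](COCc2cc(OC)c(O[Si](C(C)C)(C(C)C)C(C)C)c(OC)c2)[C@@H](c3cc(OC)c(O[Si](C(C)C)(C(C)C)C(C)C)c(OC)c3)O1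
F6 | step 11 | [3,5-dimethoxy-4-(triisopropylsilyloxy)benzyl]triphenylphosphonium bromide | COc1cc(C[P+](c2ccccc2)(c3ccccc3)c4ccccc4)cc(OC)c1O[Si](C(C)C)(C(C)C)C(C)C.[Br-]
F7 | step 11 | (2S,3R)-2-Ar-4-(Ar-methylidene)-3-[(ArCH2O)methyl]tetrahydrofuran (alkene isomers) | C(=C1CO[C@H](c2cc(OC)c(O[Si](C(C)C)(C(C)C)C(C)C)c(OC)c2)[C@H]1COCc3cc(OC)c(O[Si](C(C)C)(C(C)C)C(C)C)c(OC)c3)c4cc(OC)c(O[Si](C(C)C)(C(C)C)C(C)C)c(OC)c4
F8 | step 11 | (3S,4R,5S)-5-Ar-3-[Ar(hydroxy)methyl]-4-[(ArCH2O)methyl]tetrahydrofuran-3-ol (epimers at the benzylic carbinol) | OC(c1cc(OC)c(O[Si](C(C)C)(C(C)C)C(C)C)c(OC)c1)[C@@]2(O)CO[C@H](c3cc(OC)c(O[Si](C(C)C)(C(C)C)C(C)C)c(OC)c3)[C@H]2COCc4cc(OC)c(O[Si](C(C)C)(C(C)C)C(C)C)c(OC)c4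
F9 | step 5 | (R)-2-Ar-3-(hydroxyimino)-2,3-dihydro-4H-pyran-4-one | O=C1C=CO[C@H](c2cc(OC)c(O[Si](C(C)C)(C(C)C)C(C)C)c(OC)c2)C1=NO
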